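## Retrosynthetic overview
- **Feature:** ring A (the phenol ring) is a run of four adjacent C–Br carbons, C3–C4–C5–C6. Its two ends are bridged by the vicinal oxygen-bearing pair C1(OH)–C2(O–ring B), so it splits into a C4 perbromodiene and a C2 alkene that carries both oxygens.
- **Last disconnection:** the O–Si bond of a silyl ether on the C1 phenol oxygen.
- **Key disconnection:** C1–C6 and C2–C3. This leads back to tetrabromothiophene 1,1-dioxide (sulfur is a traceless bridge, lost as SO2) and the bis(trimethylsilyl) ketene acetal of (2-bromophenoxy)acetic acid. The surplus silyloxy group on C1 is the leaving group that delivers aromaticity.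
- **Fragments:** the diene comes from S-oxidation of tetrabromothiophene. The alkene comes from Williamson etherification of 2-bromophenol with bromoacetic acid, then silylation, enolisation and silylation.
- **Ring order:** ring B is bought with its bromine in place, and ring A is the only ring formed. No brominating agent is used anywhere in the route.

Key step: step 4

Remark: the target has no stereocentre, and rotation about the two aryl–O bonds is taken to be fast, so the compound is achiral and the demand for a single enantiomer is met trivially. Ring A is numbered C1 (OH), C2 (OAr), C3–C6 (Br).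

## Route

Step 1
Reactants: 1 2,3,4,5-tetrabromothiophene
Product: 3 2,3,4,5-tetrabromothiophene 1,1-dioxide, via tetrabromothiophene 1-oxide 2 (not isolated)
Conditions: mCPBA (3.5 equiv, in portions), ClCH2CH2Cl, 70 °C; cool, filter off the acid, recrystallise
Reagents that add atoms: mCPBA (3-chloroperoxybenzoic acid), OOC(=O)c1cccc(Cl)c1
Why: Peracid S-oxidation of a thiophene is the standard route to tetrahalothiophene 1,1-dioxides: the slow first oxygen transfer breaks the aromaticity, sulfoxide 2 is oxidised faster than 1 and so should not build up, and the four bromines suppress the self-dimerisation typical of simple thiophene dioxides.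

Step 2
Reactants: 4 2-bromophenol; 5 bromoacetic acid
Product: 6 (2-bromophenoxy)acetic acid
Conditions: NaOH (aq), reflux; then HCl (aq) to pH 1, filter
Reagents that add atoms: none
Why: Williamson ether synthesis, in which the phenoxide displaces bromide from bromoacetate by SN2 while the aryl C–Br bond is inert to aqueous hydroxide.

Step 3
Reactants: 6 (2-bromophenoxy)acetic acid
Product: 8 2-(2-bromophenoxy)-1,1-bis(trimethylsilyloxy)ethene, via trimethylsilyl (2-bromophenoxy)acetate 7 (not isolated)
Conditions: (i) LiHMDS (1.05 equiv), THF, 0 °C, then TMSCl (2.4 equiv), 0 °C → rt; (ii) −78 °C, LiHMDS (1.15 equiv) added slowly, → rt; pentane, filtration under Ar, Kugelrohr distillation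
Reagents that add atoms: chlorotrimethylsilane (TMSCl), C[Si](C)(C)Cl
Why: O-silylation of the lithium carboxylate, then kinetic enolisation of silyl ester 7 with O-silylation under internal-quench conditions, is the standard preparation of bis(silyl) ketene acetals (the same enolisation as in glycolate Ireland–Claisen reactions); the aryloxy group acidifies the α-protons enough for LiHMDS, which at −78 °C does not metalate the ring next to bromine, and two identical silyloxy groups leave no alkene geometry to control.

Step 4
Reactants: 3 2,3,4,5-tetrabromothiophene 1,1-dioxide; 8 2-(2-bromophenoxy)-1,1-bis(trimethylsilyloxy)ethene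
Product: 11 [2,3,4,5-tetrabromo-6-(2-bromophenoxy)phenoxy]trimethylsilane, via bridged sulfone adduct 9 (not isolated), via bis(silyloxy)cyclohexadiene 10 (not isolated)
Conditions: 8 (2.2 equiv; the excess takes up liberated silanol), PhMe, 0 °C → rt, then 90 °C, slow Ar sweep, dark; evaporate, use crude
Reagents that add atoms: none
Why: The sulfone-lowered LUMO of diene 3 and the HOMO of the triply oxygenated alkene 8 are matched for an inverse-electron-demand Diels–Alder reaction, which should run as a strongly asynchronous [4+2] (or through a short-lived zwitterion in which the CH(OAr) carbon bonds first to a brominated carbon next to sulfur and the sulfonyl-stabilised allyl anion then closes on the bis(silyloxy)carbenium carbon) to give bridged sulfone 9. Adduct 9 should lose SO2 by cheletropic retro-addition at the reaction temperature, and in the resulting diene 10 the oxygen-assisted departure of one Me3SiO group from C1 together with the C2 proton (a 1,2-elimination driven by aromatisation) gives 11. The closest known reactions are the benzannulations of tetrachloro- and tetrabromothiophene 1,1-dioxide with enol ethers and other alkenes, in which SO2 leaves spontaneously, and the alcohol-eliminating aromatisations that follow addition of ketene acetals to 2-pyrones and 1,2,4,5-tetrazines. Ring A, the only ring formed, is closed by an intermolecular [4+2] cycloaddition that makes C1–C6 and C2–C3 in one operation, with four ring carbons from 3 and two from 8. The stereocentres of 9 and 10 are transient, arise as racemates whose endo or exo sense is of no consequence, and vanish on aromatisation, so nothing has to be controlled. The selectivity needed is an aromatisation that keeps the aryloxy group and all four bromines: C2 has no hydrogen-bearing neighbour, so ArOH cannot be eliminated, quaternary C1 must give up a substituent and holds only silyloxy groups, the mirror symmetry of 3 removes any regiochemical choice, and even adventitious hydrolysis of the silyl ketal in 10 leads to the keto tautomer of 12.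

Step 5
Reactants: 11 [2,3,4,5-tetrabromo-6-(2-bromophenoxy)phenoxy]trimethylsilane
Product: 12 3,4,5,6-tetrabromo-2-(2-bromophenoxy)phenol
Conditions: 1 M HCl (aq), THF, rt, dark; chromatography
Reagents that add atoms: none
Why: Acid-catalysed hydrolysis of an aryl trimethylsilyl ether should be very fast here because the tetrabromophenol is a good leaving group at silicon; acidic rather than basic or fluoride conditions keep the product protonated, which shuts off attack of a phenoxide on the C–Br carbon of ring B (dibenzodioxin formation), and any 10 left in the crude converges on 12 through its dienone tautomer.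

## Compound list
1 | 2,3,4,5-tetrabromothiophene | Brc1sc(Br)c(Br)c1Br | starting material
2 | 2,3,4,5-tetrabromothiophene 1-oxide | O=S1C(Br)=C(Br)C(Br)=C1Br | intermediate
3 | 2,3,4,5-tetrabromothiophene 1,1-dioxide | O=S1(=O)C(Br)=C(Br)C(Br)=C1Br | intermediate
4 | 2-bromophenol | Oc1ccccc1Br | starting material
5 | bromoacetic acid | OC(=O)CBr | starting material
6 | (2-bromophenoxy)acetic acid | OC(=O)COc1ccccc1Br | intermediate
7 | trimethylsilyl (2-bromophenoxy)acetate | C[Si](C)(C)OC(=O)COc1ccccc1Br | intermediate
8 | 2-(2-bromophenoxy)-1,1-bis(trimethylsilyloxy)ethene | C[Si](C)(C)OC(O[Si](C)(C)C)=COc1ccccc1Br | intermediate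
9 | 1,2,3,4-tetrabromo-6-(2-bromophenoxy)-5,5-bis(trimethylsilyloxy)-7-thiabicyclo[2.2.1]hept-2-ene 7,7-dioxide (racemic, endo/exo undefined, transient) | O=S1(=O)C2(Br)C(Br)=C(Br)C1(Br)C(O[Si](C)(C)C)(O[Si](C)(C)C)C2Oc3ccccc3Br | intermediate
10 | 1,2,3,4-tetrabromo-5-(2-bromophenoxy)-6,6-bis(trimethylsilyloxy)cyclohexa-1,3-diene (racemic, transient) | BrC1=C(Br)C(Br)=C(Br)C(O[Si](C)(C)C)(O[Si](C)(C)C)C1Oc2ccccc2Br | intermediate
11 | [2,3,4,5-tetrabromo-6-(2-bromophenoxy)phenoxy]trimethylsilane | C[Si](C)(C)Oc1c(Br)c(Br)c(Br)c(Br)c1Oc1ccccc1Br | intermediate
12 | 3,4,5,6-tetrabromo-2-(2-bromophenoxy)phenol | Oc1c(Br)c(Br)c(Br)c(Br)c1Oc1ccccc1Br | target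

## Summary
Total step count: 5.
Longest linear sequence: 4 steps (2, 3, 4, 5).

## Steps most likely to fail

**Step 4 (key step).**
- **What may go wrong:** after the first C–C bond forms, the dipolar intermediate may shed bromide or shift a silyl group instead of closing the second bond. The crowded trisubstituted alkene may also add so slowly that protodesilylation by liberated silanol consumes it.
- **Fallback:** ring A is no longer built; the diaryl ether C–O bond is made instead by metal-free O-arylation. This path takes over none of the intermediates. It branches off before 1 and 4, at the level of purchased materials, and comes back to the route at 12. Guaiacol is exhaustively brominated (excess Br2, Fe powder, AcOH, heat) to 3,4,5,6-tetrabromo-2-methoxyphenol F1. Separately, 1-bromo-2-iodobenzene is oxidised with mCPBA/TsOH·H2O in MeCN and treated with 1,3,5-trimethoxybenzene to give (2-bromophenyl)(2,4,6-trimethoxyphenyl)iodonium tosylate F2. F1 and F2 with K2CO3 in toluene at about 50 °C should transfer the less electron-rich, ortho-substituted 2-bromophenyl group to oxygen, giving 1,2,3,4-tetrabromo-5-(2-bromophenoxy)-6-methoxybenzene F3. BBr3 in CH2Cl2 (−78 °C → rt) then cleaves the methyl ether to 12.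

**Step 3.**
- **What may go wrong:** the enolate may condense with the silyl ester, silylation may occur partly at carbon, or the very moisture-sensitive bis(trimethylsilyl) acetal may hydrolyse during isolation.
- **Fallback:** both the lithium amide and the trimethylsilyl group are dropped. The path sets out from 6. Soft enolisation with TBSOTf (2.3 equiv) and Et3N in CH2Cl2 should give 2-(2-bromophenoxy)-1,1-bis(tert-butyldimethylsilyloxy)ethene F4; here the silyl triflate activates the carboxyl oxygen and the amine removes the α-proton. F4 tolerates a cold aqueous wash. It takes the place of 8 in the cycloaddition with 3 and, by the same cascade, should give tert-butyl(dimethyl)[2,3,4,5-tetrabromo-6-(2-bromophenoxy)phenoxy]silane F5. TBAF buffered with AcOH in THF cleaves the silyl ether, and the path comes back at 12.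

**Step 1.**
- **What may go wrong:** four bromines strongly deactivate the sulfur of 1, so oxygen transfer may stall, and long heating with peracid may erode the product.
- **Fallback:** a more electron-rich surrogate is oxidised and the α-bromines are restored afterwards. The path sets out from 1. Double Br/Li exchange at the two α-positions (n-BuLi, 2 equiv, THF, −78 °C) followed by TMSCl gives 3,4-dibromo-2,5-bis(trimethylsilyl)thiophene F6. mCPBA in CH2Cl2 should oxidise this readily to 3,4-dibromo-2,5-bis(trimethylsilyl)thiophene 1,1-dioxide F7. Twofold ipso-bromodesilylation (Br2, AgBF4, CH2Cl2) brings the path back at 3.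

## Further compounds
F1 | step 4 | 3,4,5,6-tetrabromo-2-methoxyphenol | COc1c(O)c(Br)c(Br)c(Br)c1Br
F2 | step 4 | (2-bromophenyl)(2,4,6-trimethoxyphenyl)iodonium tosylate | COc1cc(OC)c([I+]c2ccccc2Br)c(OC)c1.Cc1ccc(cc1)S(=O)(=O)[O-]
F3 | step 4 | 1,2,3,4-tetrabromo-5-(2-bromophenoxy)-6-methoxybenzene | COc1c(Br)c(Br)c(Br)c(Br)c1Oc1ccccc1Br
F4 | step 3 | 2-(2-bromophenoxy)-1,1-bis(tert-butyldimethylsilyloxy)ethene | CC(C)(C)[Si](C)(C)OC(O[Si](C)(C)C(C)(C)C)=COc1ccccc1Br
F5 | step 3 | tert-butyl(dimethyl)[2,3,4,5-tetrabromo-6-(2-bromophenoxy)phenoxy]silane | CC(C)(C)[Si](C)(C)Oc1c(Br)c(Br)c(Br)c(Br)c1Oc1ccccc1Br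
F6 | step 1 | 3,4-dibromo-2,5-bis(trimethylsilyl)thiophene | C[Si](C)(C)c1sc([Si](C)(C)C)c(Br)c1Br
F7 | step 1 | 3,4-dibromo-2,5-bis(trimethylsilyl)thiophene 1,1-dioxide | C[Si](C)(C)C1=C(Br)C(Br)=C([Si](C)(C)C)S1(=O)=O
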